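The readings were computed for substances that don't exist; noise was put on by code.

Start with an easy count. Left-handed substrate becomes left-handed product or stays, so whatever those two hold beyond the left-handed half of the charge has crossed over from right-handed substrate through the racemization catalyst.

| setting | dusk | spring | summer | grey | violet | red |
|---|---|---|---|---|---|---|
| left-handed substrate | 0.99 M | 0.99 M | 0.99 M | 0.99 M | 0.99 M | 0.99 M |
| right-handed substrate | 0.99 M | 0.99 M | 0.99 M | 0.99 M | 0.99 M | 0.99 M |
| coupling partner | 2.5 equiv | 2.5 equiv | 2.5 equiv | 2.50 equiv | 2.50 equiv | 2.50 equiv |
| free catalyst | 2.5 mol% | 2.5 mol% | 2.5 mol% | 2.5 mol% | 2.5 mol% | 2.5 mol% |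
| racemization catalyst | 0.63 mol% | 0.92 mol% | 1.7 mol% | 0.6 mol% | 1 mol% | 1.5 mol% |
| remark | run made earlier | run made earlier | run made earlier |  |  |  |
| time |  |  |  | 15 h | 15 h | 15 h |

| run | time / h | left-handed product / % | left-handed substrate / % |
|---|---|---|---|
| dusk | 1.33 | 15 | 31 |
| dusk | 4.00 | 38 | 17 |
| dusk | 8.00 | 49 | 13 |
| dusk | 10.0 | 57 | 14 |
| dusk | 15.0 | 63 | 13 |
| spring | 3.00 | 33 | 22 |
| spring | 6.00 | 44 | 18 |
| spring | 10.0 | 57 | 13 |
| spring | 12.0 | 62 | 10 |
| spring | 15.0 | 64 | 9 |
| summer | 1.33 | 18 | 37 |
| summer | 4.00 | 38 | 21 |
| summer | 8.00 | 52 | 16 |
| summer | 10.0 | 58 | 12 |
| summer | 15.0 | 64 | 9 |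

(standard deviation of a reading: 2 percentage points)

- free catalyst is single-handed; left-handed substrate and right-handed substrate are mirror images of each other, charged as a racemate, each of them at the stated concentration
- steps under discussion: coupling partner + free catalyst + left-handed substrate -> free catalyst + left-handed product; coupling partner + free catalyst + right-handed substrate -> free catalyst + right-handed product; free catalyst -> spent catalyst; left-handed substrate + racemization catalyst <-> right-handed substrate + racemization catalyst
- "hardly changes" means that all values lie within two and a half points (for a concentration: within two and a half percent of the largest)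

1. amount of left-handed product at the end, in percent of the left-handed substrate and right-handed substrate together charged for grey, violet, red, in this order
2. the shape of the row from first to last (rises all the way / hardly changes / rises, then falls / falls all the way / falls, then rises)

We read the summer table between 4.00 h and 8.00 h. Left-handed product plus left-handed substrate rises by 9 percentage points. Right-handed product is unread, so we count it as nil, which overstates the right-handed substrate. The mean excess of right-handed over left-handed substrate then reads 18 points.

We call τx, the crossing time, the time in which the crossing would carry over one such excess at that pace. The summer reading gives τx = 8.00 h, with the scatter of its readings.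

The same rows give τc, the coupling time of left-handed substrate, treated as pseudo-first-order: its mean amount over its rate of loss to product, 5.29 h.

Taking the crossing pace as proportional to loading, τx becomes 22.7 h for grey, 13.6 h for violet and 9.07 h for red. Each reads longer than τc, but our nil count inflates these readings, so we call neither step the slow one. τx shortens from grey to red, so we expect the row to rise. The end readings of 63%, 64% and 64% differ by less than their scatter of 2 points, so they cannot show a rise of a few points.

The forecast differs from our reckoning. It gives 63%, 64% and 64.5%, shape hardly changes, holding that “The extra racemization gives little extra yield”.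

The flask gives 62.1%, 65.2% and 67.2%: the row rises all the way.

    coupling partner + free catalyst + left-handed substrate → free catalyst + left-handed product (k = 0.00180 M⁻² s⁻¹)
    coupling partner + free catalyst + right-handed substrate → free catalyst + right-handed product (k = 1.90 × 10⁻⁴ M⁻² s⁻¹)
    free catalyst → spent catalyst (k = 4.50 × 10⁻⁶ s⁻¹)
    left-handed substrate + racemization catalyst ⇌ right-handed substrate + racemization catalyst, rate k4*[racemization catalyst]*[left-handed substrate] forward; the back reaction follows from the equilibrium constant (k = 0.00480 M⁻¹ s⁻¹)

Scaled by loading, τx in grey stands at 2.50 times τx in red. With the last constant above, k4, τx = 1/(k4·[racemization catalyst]) comes to 9.74 h in grey and 3.90 h in red, so the run holds 1.54 crossing times in grey and 3.85 in red. At 15 h, grey ends with 17.4% right-handed substrate, more than the 12.9% of red.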